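**Plan**

1. Cage locants used below (caged-xanthone style): C5 prenylated ether carbon, C6 ketone, C7 carbinol bridgehead, C8=C8a alkene, C9 carboxyl carbon, C10a oxygenated bridgehead.
2. Retrosynthesis: the spiro acylal is cut at its O(C10a)–C bond (oxa-Michael) and then at the C9–O ester bond, giving a cage dihydroxy acid and a pyrano-fused prenyl hydroxyquinone. The cage is cut at C7–C8 and C8a–C10a (methyl propiolate), and the resulting 6-oxabicyclo[3.2.1]octane-4,8-dione at its C5–O and C5–prenyl bonds.
3. Enabling feature: in the bicyclo[2.2.2]octene ring the C8=C8a bridge joins C7, which is α to the C6 ketone, to the carbinol carbon C10a. C7 is therefore an enolate carbon, C10a a ketone carbon and C8=C8a–C9 an ynoate.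
4. Forward ring order: cyclohexane (dearomatised 2,4-dimethoxyphenol) → tetrahydrofuran ether bridge → bicyclo[2.2.2]octene (key step) → ester link to the chromenequinone (made from phloroglucinol) → spiro 1,3-dioxin-4-one.
5. Stereochemistry: a rhodium/(S)-BINAP conjugate addition sets the ring-fusion CH; cis-bridging relays it to C5 and the cage closure to C7 and C10a; the spiro carbon and the adjacent CH(prenyl) are set last under thermodynamic control.

Key step: step 9

Assumption 1: Luche reduction of 4 is taken to give mainly the alcohol cis to the isopropenyl group, as with other 5-substituted cyclohexenones; this centre is erased by enolisation in step 9, so either epimer serves.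
Assumption 2: the quinone monoketal is taken to follow the facial model of cyclohex-2-enone in step 2, so that (S)-BINAP gives the (S)-adduct; if the sense is opposite, (R)-BINAP is used.
Assumption 3: 1,3-diones 9 and 11 are drawn as diketo tautomers although they should exist largely as enols, so the carbon between the carbonyls is not a fixed stereocentre.

**Route**

Step 1
Reactants: 1 2,4-dimethoxyphenol
Product: 2 2,4,4-trimethoxycyclohexa-2,5-dien-1-one
Conditions: PhI(OAc)2 (1.1 equiv), MeOH, 0 °C
Reagents that add atoms: methanol, CO
Why: Oxidative dearomatisation of a 4-methoxyphenol with a trivalent-iodine reagent, in which methanol attacks the para carbon that already carries a methoxy group and gives the para-quinone monoketal.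

Step 2
Reactants: 2 2,4,4-trimethoxycyclohexa-2,5-dien-1-one; 3 isopropenylboronic acid pinacol ester
Product: 4 (S)-2,4,4-trimethoxy-5-(prop-1-en-2-yl)cyclohex-2-en-1-one
Conditions: [RhCl(C2H4)2]2 (2.5 mol %), (S)-BINAP (6 mol %), aq. KOH (0.5 equiv), 1,4-dioxane–H2O 10:1, 40 °C
Reagents that add atoms: isopropenylboronic acid pinacol ester (compound 3), CC(=C)B1OC(C)(C)C(C)(C)O1
Why: Rhodium-catalysed asymmetric conjugate addition (Hayashi–Miyaura reaction), in which the alkenyl–rhodium species inserts the unsubstituted enone double bond rather than the methoxy-bearing one and the BINAP ligand selects the enone face, so that the future ring-fusion CH is formed as the S centre.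

Step 3
Reactants: 4 (S)-2,4,4-trimethoxy-5-(prop-1-en-2-yl)cyclohex-2-en-1-one
Product: 5 (1S,5S)-2,4,4-trimethoxy-5-(prop-1-en-2-yl)cyclohex-2-en-1-ol
Conditions: NaBH4, CeCl3·7H2O, MeOH, −78 °C; aq. NaHCO3
Reagents that add atoms: none
Why: Luche reduction gives clean 1,2-reduction of the α-methoxy enone, with hydride delivered anti to the C5 substituent so that the hydroxyl should be cis to the isopropenyl group (a centre that is later erased).

Step 4
Reactants: 5 (1S,5S)-2,4,4-trimethoxy-5-(prop-1-en-2-yl)cyclohex-2-en-1-ol
Product: 6 4-methoxybenzyl (PMB) ether of 5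
Conditions: NaH, 4-methoxybenzyl chloride, n-Bu4NI (cat.), THF–DMF, 0 °C to rt
Reagents that add atoms: 4-methoxybenzyl chloride, COc1ccc(CCl)cc1
Why: Williamson etherification under basic conditions that leave the ketal and enol ether untouched; the PMB group is chosen because it survives the aqueous acid of step 6, cannot migrate in the enolate of step 9 and is removed oxidatively.

Step 5
Reactants: 6 PMB ether of 5
Product: 7 2-[(1S,5S)-2,2,4-trimethoxy-5-(4-methoxybenzyloxy)cyclohex-3-en-1-yl]propan-2-ol
Conditions: Co(acac)2 (20 mol %), PhSiH3, O2 (1 atm), THF, rt; then PPh3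
Reagents that add atoms: dioxygen, O=O
Why: Mukaiyama hydration (cobalt-hydride hydrogen-atom transfer, capture of the tertiary radical by O2, reduction of the peroxide) gives the Markovnikov tertiary alcohol, and the unhindered 1,1-disubstituted alkene should react ahead of the trisubstituted enol ether whose β-carbon is neopentylic.

Step 6
Reactants: 7 2-[(1S,5S)-2,2,4-trimethoxy-5-(4-methoxybenzyloxy)cyclohex-3-en-1-yl]propan-2-ol
Product: 9 (4S,6S)-6-(2-hydroxypropan-2-yl)-4-(4-methoxybenzyloxy)cyclohexane-1,3-dione, via methoxyenone 8 (not isolated)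
Conditions: 1 M aq. HCl–THF (1:4), 0 °C to rt
Reagents that add atoms: water, O
Why: Acid hydrolysis of a ketal and an enol ether (a masked 1,3-dione): the ionised ketal is captured by water to give vinylogous ester 8, which hydrolyses further to the dione; cold dilute acid spares the PMB ether and the tertiary alcohol, and the ring-fusion CH should hold its configuration because the dione sits as its enol.

Step 7
Reactants: 9 (4S,6S)-6-(2-hydroxypropan-2-yl)-4-(4-methoxybenzyloxy)cyclohexane-1,3-dione; 10 prenyl acetate
Product: 11 (4S,6S)-6-(2-hydroxypropan-2-yl)-4-(4-methoxybenzyloxy)-2-(3-methylbut-2-en-1-yl)cyclohexane-1,3-dione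
Conditions: Pd(PPh3)4 (5 mol %), Et3N, THF, 40 °C
Reagents that add atoms: prenyl acetate (compound 10), CC(C)=CCOC(C)=O
Why: Tsuji–Trost allylation, in which the soft dione enolate attacks the π-prenyl complex formed by zerovalent palladium at its unsubstituted terminus to give the linear C-prenyl product, while any O-allylated material re-ionises and is funnelled to carbon.

Step 8
Reactants: 11 2-prenyl-1,3-dione
Product: 12 (1S,3S,5R)-3-(4-methoxybenzyloxy)-7,7-dimethyl-5-(3-methylbut-2-en-1-yl)-6-oxabicyclo[3.2.1]octane-4,8-dione
Conditions: PhI(OAc)2 (1.2 equiv), CH2Cl2, 0 °C to rt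
Reagents that add atoms: none
Why: Intramolecular α-oxygenation of a 2-substituted 1,3-dicarbonyl compound by a trivalent-iodine reagent (oxidative cycloetherification): the iodane-bound enol is displaced at C5 by the tertiary hydroxyl with loss of iodobenzene, and because the O–CMe2 tether can only bridge cis, the C5 configuration follows from the ring-fusion CH and the prenyl group goes to the opposite face.

Step 9
Reactants: 12 oxabicyclic dione; 13 methyl propiolate
Product: 16 methyl 7-hydroxy-1-(4-methoxybenzyloxy)-5,5-dimethyl-3-(3-methylbut-2-en-1-yl)-2-oxo-4-oxatricyclo[4.3.1.0^3,7]dec-8-ene-8-carboxylate (cage hydroxy ester), via lithium enolate 14 (not isolated), via lithium allenolate 15 (not isolated)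
Conditions: LiN(SiMe3)2 (1.05 equiv), THF, −78 °C; methyl propiolate (1.3 equiv, slow addition), −78 to −30 °C; AcOH, −78 °C
Reagents that add atoms: methyl propiolate (compound 13), C#CC(=O)OC
Why: Anionic tandem Michael–aldol annulation: LiN(SiMe3)2 removes the C7 hydrogen, the only enolisable one because C5 is quaternary and the ring-fusion CH is a bridgehead, enolate 14 adds through C7 to the β-carbon of the ynoate (C7–C8), and lithium allenolate 15 attacks the angle-strained bridging C10a ketone through its ester-bearing carbon (C8a–C10a). The closest known reaction type is conjugate addition of an enolate to an alkynoate with intramolecular aldol capture of the allenolate, the alkyne counterpart of the double-Michael bridging annulations that give bicyclo[2.2.2]octanes. The one ring closed, the bicyclo[2.2.2]octene, forms by a 6-exo-trig aldol through a boat cyclohexanone with C7 and C10a as bow and stern, whereas closure on the C6 carbonyl would need a four-membered ring. C7 is controlled by the enolate face, since the endo methyl of the O–CMe2 bridge blocks one side and the ynoate must bond on the side carrying the C10a carbonyl; C10a is controlled by the tether, which reaches only that face of the ketone, so both centres follow from C5 and the ring-fusion CH. The step needs Michael addition to outrun proton transfer from the alkyne C–H and needs the C7–C8 bond on the syn face; a preformed lithium enolate at −78 °C, slow addition of a slight excess of ynoate and the rigid bicycle are meant to secure this. The PMB ether is used at C7 because, unlike a silyl ether, it cannot migrate to the enolate oxygen and transpose the nucleophilic carbon.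

Step 10
Reactants: 16 cage hydroxy ester PMB ether
Product: 17 methyl 1,7-dihydroxy-5,5-dimethyl-3-(3-methylbut-2-en-1-yl)-2-oxo-4-oxatricyclo[4.3.1.0^3,7]dec-8-ene-8-carboxylate
Conditions: DDQ (1.5 equiv), CH2Cl2–pH 7 buffer 10:1, 0 °C to rt
Reagents that add atoms: none
Why: Oxidative PMB cleavage (benzylic hydride abstraction by DDQ, hydrolysis of the oxocarbenium ion) works for tertiary ethers and leaves the prenyl alkene, enoate, ketone and tertiary alcohol untouched.

Step 11
Reactants: 17 cage dihydroxy ester
Product: 18 1,7-dihydroxy-5,5-dimethyl-3-(3-methylbut-2-en-1-yl)-2-oxo-4-oxatricyclo[4.3.1.0^3,7]dec-8-ene-8-carboxylic acid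
Conditions: Me3SnOH (5 equiv), 1,2-dichloroethane, 70 °C; then 5% aq. HCl wash
Reagents that add atoms: trimethyltin hydroxide, C[Sn](C)(C)O
Why: Near-neutral hydrolysis of a hindered methyl ester with trimethyltin hydroxide avoids free hydroxide, which could provoke retro-aldol opening at C10a or α-ketol rearrangement at C6/C7.

Step 12
Reactants: 19 phloroglucinol; 20 3-methylbut-2-enal
Product: 21 2,2-dimethyl-2H-chromene-5,7-diol
Conditions: pyridine, 110 °C, phloroglucinol in twofold excess
Reagents that add atoms: 3-methylbut-2-enal (compound 20), CC(C)=CC=O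
Why: Chromene annulation of a phenol with an enal (condensation to an ortho-quinone methide, then oxa-6π electrocyclisation); the symmetry of phloroglucinol leaves one possible mono-adduct and the excess of triol limits a second annulation.

Step 13
Reactants: 21 2,2-dimethyl-2H-chromene-5,7-diol
Product: 22 7-hydroxy-2,2-dimethyl-2H-chromene-5,8-dione
Conditions: ON(SO3K)2 (2.2 equiv), KH2PO4, H2O–acetone, 0 °C to rt
Reagents that add atoms: potassium nitrosodisulfonate, [K+].[K+].[O-]S(=O)(=O)N([O])S(=O)(=O)[O-]
Why: Teuber oxidation, in which the phenoxyl radical is oxygenated at the free position para to the C5 hydroxyl (C8) rather than at C6 between the two hydroxyls, giving the 2-hydroxy-1,4-quinone.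

Step 14
Reactants: 22 7-hydroxy-2,2-dimethyl-2H-chromene-5,8-dione; 23 prenyl bromide
Product: 24 7-hydroxy-2,2-dimethyl-6-(3-methylbut-2-en-1-yl)-2H-chromene-5,8-dione
Conditions: LiH, DMSO, rt; then prenyl bromide
Reagents that add atoms: prenyl bromide (compound 23), CC(C)=CCBr
Why: C-alkylation of the ambident anion of a 2-hydroxy-1,4-quinone with an allylic bromide, where the lithium salt in DMSO favours reaction at C6, the only nucleophilic carbon, and O-alkylation is the known competing path.

Step 15
Reactants: 18 cage dihydroxy acid; 24 prenyl hydroxyquinone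
Product: 25 2,2-dimethyl-6-(3-methylbut-2-en-1-yl)-5,8-dioxo-5,8-dihydro-2H-chromen-7-yl ester of acid 18 (acyloxyquinone)
Conditions: EDC·HCl (1.5 equiv), DMAP (0.2 equiv), CH2Cl2, 0 °C; short silica plug
Reagents that add atoms: none
Why: Steglich-type acylation of the vinylogous acid, in which the hydroxyquinone oxygen is far more reactive than the two hindered tertiary alcohols of 18 and acylation on the C7 oxygen keeps the para-quinone.

Step 16
Reactants: 25 acyloxyquinone
Product: 27 CNP0222516.1 (target), via spiro enol 26 (not isolated)
Conditions: i-Pr2NEt (0.2 equiv), CH2Cl2, 0 °C to rt; AcOH quench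
Reagents that add atoms: none
Why: Proposed new method: general-base-catalysed intramolecular oxa-Michael addition of the C10a tertiary hydroxyl to the acyloxy-bearing quinone carbon (6-exo-trig, that carbon being β to the quinone carbonyl across the prenylated carbon) gives enol 26, which is protonated at the prenylated carbon by the ammonium ion to give the spiro acylal; the closest known reaction type is spiroketal formation by intramolecular oxa-Michael addition to β-alkoxy enones (as in the double hetero-Michael spiroketalisation of ynones), here with an acyloxy group on the accepting carbon; the addition is reversible, so the spiro carbon and the epimerisable CH(prenyl) centre are expected, not assured, to settle in the target arrangement, with the prenyl group anti to the cage oxygen.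

**Compound list**

1 | 2,4-dimethoxyphenol | COc1ccc(O)c(OC)c1 | starting material
2 | 2,4,4-trimethoxycyclohexa-2,5-dien-1-one | O=C1C=CC(OC)(OC)C=C1OC | intermediate
3 | isopropenylboronic acid pinacol ester | CC(=C)B1OC(C)(C)C(C)(C)O1 | starting material
4 | (S)-2,4,4-trimethoxy-5-(prop-1-en-2-yl)cyclohex-2-en-1-one | O=C1C[C@@H](C(C)=C)C(OC)(OC)C=C1OC | intermediate
5 | (1S,5S)-2,4,4-trimethoxy-5-(prop-1-en-2-yl)cyclohex-2-en-1-ol (OH cis to isopropenyl) | O[C@H]1C[C@@H](C(C)=C)C(OC)(OC)C=C1OC | intermediate
6 | 4-methoxybenzyl ether of 5 | COc1ccc(CO[C@H]2C[C@@H](C(C)=C)C(OC)(OC)C=C2OC)cc1 | intermediate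
7 | 2-[(1S,5S)-2,2,4-trimethoxy-5-(4-methoxybenzyloxy)cyclohex-3-en-1-yl]propan-2-ol | COc1ccc(CO[C@H]2C[C@@H](C(C)(C)O)C(OC)(OC)C=C2OC)cc1 | intermediate
8 | (4S,6S)-6-(2-hydroxypropan-2-yl)-3-methoxy-4-(4-methoxybenzyloxy)cyclohex-2-en-1-one (not isolated) | COc1ccc(CO[C@H]2C[C@@H](C(C)(C)O)C(=O)C=C2OC)cc1 | intermediate
9 | (4S,6S)-6-(2-hydroxypropan-2-yl)-4-(4-methoxybenzyloxy)cyclohexane-1,3-dione | COc1ccc(CO[C@H]2C[C@@H](C(C)(C)O)C(=O)CC2=O)cc1 | intermediate
10 | prenyl acetate | CC(C)=CCOC(C)=O | starting material
11 | (4S,6S)-6-(2-hydroxypropan-2-yl)-4-(4-methoxybenzyloxy)-2-(3-methylbut-2-en-1-yl)cyclohexane-1,3-dione | COc1ccc(CO[C@H]2C[C@@H](C(C)(C)O)C(=O)C(CC=C(C)C)C2=O)cc1 | intermediate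
12 | (1S,3S,5R)-3-(4-methoxybenzyloxy)-7,7-dimethyl-5-(3-methylbut-2-en-1-yl)-6-oxabicyclo[3.2.1]octane-4,8-dione (bicycle C3 = cage C7, C4 = C6, C5 = C5, C8 = C10a) | COc1ccc(CO[C@H]2C[C@H]3C(C)(C)O[C@@](CC=C(C)C)(C2=O)C3=O)cc1 | intermediate
13 | methyl propiolate | C#CC(=O)OC | starting material
14 | lithium C6–C7 enolate of 12 (not isolated) | [Li+].[O-]C1=C(OCc2ccc(OC)cc2)C[C@H]3C(C)(C)O[C@]1(CC=C(C)C)C3=O | intermediate
15 | lithium allenolate from C7 Michael addition (not isolated) | [Li+].COC([O-])=C=C[C@]1(OCc2ccc(OC)cc2)C[C@H]3C(C)(C)O[C@@](CC=C(C)C)(C1=O)C3=O | intermediate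
16 | methyl 7-hydroxy-1-(4-methoxybenzyloxy)-5,5-dimethyl-3-(3-methylbut-2-en-1-yl)-2-oxo-4-oxatricyclo[4.3.1.0^3,7]dec-8-ene-8-carboxylate (cage configuration as in the target) | COC(=O)C1=C[C@]3(OCc2ccc(OC)cc2)C[C@H]4C(C)(C)O[C@@](CC=C(C)C)(C3=O)[C@@]14O | intermediate
17 | methyl 1,7-dihydroxy-5,5-dimethyl-3-(3-methylbut-2-en-1-yl)-2-oxo-4-oxatricyclo[4.3.1.0^3,7]dec-8-ene-8-carboxylate | COC(=O)C1=C[C@]3(O)C[C@H]4C(C)(C)O[C@@](CC=C(C)C)(C3=O)[C@@]14O | intermediate
18 | 1,7-dihydroxy-5,5-dimethyl-3-(3-methylbut-2-en-1-yl)-2-oxo-4-oxatricyclo[4.3.1.0^3,7]dec-8-ene-8-carboxylic acid | OC(=O)C1=C[C@]3(O)C[C@H]4C(C)(C)O[C@@](CC=C(C)C)(C3=O)[C@@]14O | intermediate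
19 | phloroglucinol | Oc1cc(O)cc(O)c1 | starting material
20 | 3-methylbut-2-enal | CC(C)=CC=O | starting material
21 | 2,2-dimethyl-2H-chromene-5,7-diol | CC1(C)C=Cc2c(O)cc(O)cc2O1 | intermediate
22 | 7-hydroxy-2,2-dimethyl-2H-chromene-5,8-dione | CC1(C)C=CC2=C(O1)C(=O)C(O)=CC2=O | intermediate
23 | prenyl bromide | CC(C)=CCBr | starting material
24 | 7-hydroxy-2,2-dimethyl-6-(3-methylbut-2-en-1-yl)-2H-chromene-5,8-dione | CC(C)=CCC1=C(O)C(=O)C2=C(C=CC(C)(C)O2)C1=O | intermediate
25 | 7-O-acyl derivative of 24 with acid 18 (acyloxyquinone, free C7 and C10a hydroxyls on the cage) | CC(C)=CCC1=C(OC(=O)C3=C[C@]4(O)C[C@H]5C(C)(C)O[C@@](CC=C(C)C)(C4=O)[C@@]35O)C(=O)C2=C(C=CC(C)(C)O2)C1=O | intermediate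
26 | spiro enol, the enol tautomer of the target at the CH(prenyl)–C=O unit (not isolated) | CC(C)=CCC1=C(O)C2=C(OC(C)(C)C=C2)C(=O)[C@@]13OC(=O)C4=C[C@]5(O)C[C@H]6C(C)(C)O[C@@](CC=C(C)C)(C5=O)[C@@]46O3 | intermediate
27 | CNP0222516.1 | CC(C)=CC[C@H]1C(=O)C2=C(OC(C)(C)C=C2)C(=O)[C@@]12OC(=O)C1=C[C@]3(O)C[C@H]4C(C)(C)O[C@@](CC=C(C)C)(C3=O)[C@@]14O2 | target

**Step count and risks**

Total: 16 steps. Longest linear sequence: 13 steps (steps 1–11, 15 and 16); steps 12–14 are the three-step branch to quinone 24.

Steps most likely to fail:

Step 16. The enolate formed by the conjugate addition may expel the carboxylate (β-elimination) faster than it is protonated at carbon, which moves the quinone from the acyl oxygen to the C10a oxygen and opens the ring; the addition may also take the wrong quinone face and give the spiro epimer. The fallback sets out from 25 and makes the ring-opening deliberate: a full equivalent of DBU in THF drives the addition–elimination (nucleophilic vinylic substitution on a quinone that carries a leaving group) to the ring-opened 2-alkoxyquinone carboxylic acid F1 after acidification. The ring is then closed from the other oxygen by acid-catalysed addition of the carboxylic acid across the alkoxy-substituted quinone C=C (camphorsulfonic acid, CH2Cl2, rt), the known enol-ether-plus-carboxylic-acid route to α-alkoxyalkyl esters. Protonation occurs at the prenylated carbon, the closure is reversible, and the sequence comes back to the route at 27.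

Step 9. Proton transfer from the alkyne C–H may quench the enolate before Michael addition, or the allenolate may collapse on the C6 carbonyl to a cyclobutene alkoxide that fragments. The fallback sets out from 12 and uses methyl acrylate in place of the ynoate under the same enolate conditions; the acceptor has no acidic hydrogen and the Michael–aldol sequence should give the saturated cage hydroxy ester F2. Its dianion (LiN(i-Pr)2, 2.2 equiv, THF, −78 °C) is selenenylated with PhSeBr at C8a to give the α-phenylselanyl ester F3. Oxidation with H2O2–pyridine brings about selenoxide syn-elimination toward C8, the only carbon with a β-hydrogen, which installs the C8=C8a alkene and returns to 16.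

Step 5. Hydrogen-atom transfer to the enol ether double bond may compete with hydration of the isopropenyl group, or reduction may take the place of oxygenation. The fallback sets out from 4 and hydrates the isopropenyl group at the enone stage, where the ring alkene is an electron-poor, α-methoxy-substituted enone, to give hydroxy enone F4 (Co(acac)2, PhSiH3, O2; PPh3). Luche reduction then gives diol F5, and etherification of the secondary allylic alkoxide (NaH 1 equiv, 4-methoxybenzyl chloride, n-Bu4NI) in the presence of the unreactive tertiary alcohol returns to 7.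

**Further compounds**

F1 | step 16 | ring-opened alkoxyquinone acid: cage acid 18 carrying the quinone of 24 as an ether on the C10a oxygen | OC(=O)C3=C[C@]4(O)C[C@H]5C(C)(C)O[C@@](CC=C(C)C)(C4=O)[C@@]35OC1=C(CC=C(C)C)C(=O)C2=C(OC(C)(C)C=C2)C1=O
F2 | step 9 | saturated cage hydroxy ester (8,9-dihydro analogue of 16, C8a epimers) | COC(=O)C1C[C@]3(OCc2ccc(OC)cc2)C[C@H]4C(C)(C)O[C@@](CC=C(C)C)(C3=O)[C@@]14O
F3 | step 9 | α-phenylselanyl ester of F2 at C8a | COC(=O)C1([Se]c5ccccc5)C[C@]3(OCc2ccc(OC)cc2)C[C@H]4C(C)(C)O[C@@](CC=C(C)C)(C3=O)[C@@]14O
F4 | step 5 | (S)-5-(2-hydroxypropan-2-yl)-2,4,4-trimethoxycyclohex-2-en-1-one | O=C1C[C@@H](C(C)(C)O)C(OC)(OC)C=C1OC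
F5 | step 5 | (1S,5S)-5-(2-hydroxypropan-2-yl)-2,4,4-trimethoxycyclohex-2-en-1-ol | O[C@H]1C[C@@H](C(C)(C)O)C(OC)(OC)C=C1OC
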